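**Retrosynthetic overview**
1. Target 17 ⇐ diol 16 (double acetylation) ⇐ 8α,17-epoxide 15, whose base-induced opening to the allylic alcohol sets the Δ7 alkene and the C17–O bond; the epoxide comes from an exocyclic Δ8(17) alkene.
2. The (13E)-enoate 12 ⇐ (Z)-enol phosphate 11 + Me2CuLi ⇐ β-keto ester 9.
3. Key C–C disconnection (C14–C15): 9 ⇐ intermolecular crossed Claisen condensation of the enolate of the C18 methyl ketone 5 with dimethyl carbonate 6.
4. 5 ⇐ (−)-sclareol 1 by oxidative removal of the vinyl group and regioselective dehydration of the 8α-OH.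
5. Rings: none are formed; the trans-decalin with C5, C9 and C10 is carried intact from sclareol.

Assumption: natural (−)-sclareol (single enantiomer, from clary sage) counts as a cheap commercial starting material. Its 5S,10S, 9α-H configuration is that of the target (5S,9R,10S; 10-CH3 β, 5-H and 9-H α). Labdane numbering is used throughout; the CIP label at C9 switches between R and S with the substitution at C8 while the geometry stays the same.

**Route**

Step 1
Reactants: 1 (−)-sclareol
Product: 3 8α-hydroxy-14,15-dinorlabdan-13-one, via labdane-8α,13,14,15-tetrol 2 (not isolated)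
Conditions: KMnO4 (4 equiv), MgSO4, acetone–H2O, 0 °C → rt
Reagents that add atoms: none
Why: Permanganate oxidative cleavage of the vinyl carbinol (syn-dihydroxylation of C14=C15, then C–C cleavage down to the C13 ketone) removes C14 and C15 while the hindered tertiary 8α-OH and the ring stereocentres are untouched.

Step 2
Reactants: 3 8α-hydroxy-14,15-dinorlabdan-13-one
Product: 5 14,15-dinorlabd-8(17)-en-13-one, via 8α-chlorosulfite 4 (not isolated)
Conditions: SOCl2 (3 equiv), pyridine (10 equiv), CH2Cl2, −78 °C; chromatography on AgNO3–SiO2 to remove endocyclic isomers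
Reagents that add atoms: none
Why: E2 dehydration through the chlorosulfite follows Barton's rule for tertiary methyl carbinols, because the equatorial 8α leaving group has an anti-periplanar hydrogen only on the axial C17 methyl, so the exocyclic Δ8(17) alkene predominates and no stereocentre is touched.

Step 3
Reactants: 5 14,15-dinorlabd-8(17)-en-13-one; 6 dimethyl carbonate
Product: 9 methyl 13-oxo-16-norlabd-8(17)-en-15-oate, via ketone potassium enolate 7 (not isolated), via keto ester potassium enolate 8 (not isolated)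
Conditions: KH (2.5 equiv), (MeO)2CO (6 equiv), THF, reflux; then 1 M HCl, 0 °C
Reagents that add atoms: none
Why: Intermolecular crossed Claisen condensation in which the methyl-side potassium enolate of ketone 5 attacks dimethyl carbonate to forge the C14–C15 bond, driven by irreversible deprotonation of the product to the stabilised enolate 8, which also fixes acylation at the unhindered CH3 and not at C12.

Step 4
Reactants: 9 methyl 13-oxo-16-norlabd-8(17)-en-15-oate
Product: 11 methyl (13Z)-13-(diethoxyphosphoryloxy)-16-norlabda-8(17),13-dien-15-oate, via keto ester sodium enolate 10 (not isolated)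
Conditions: NaH (1.1 equiv), Et2O, 0 °C; then ClP(O)(OEt)2 (1.1 equiv), 0 °C → rt
Reagents that add atoms: diethyl chlorophosphate, CCOP(=O)(Cl)OCC
Why: O-Phosphorylation of the sodium-chelated enolate (Weiler enol phosphate synthesis) traps the Z enolate, in which Na+ bridges both oxygens in ether, and so fixes the geometry of the future C13=C14 bond.

Step 5
Reactants: 11 methyl (13Z)-13-(diethoxyphosphoryloxy)-16-norlabda-8(17),13-dien-15-oate
Product: 12 methyl (13E)-labda-8(17),13-dien-15-oate
Conditions: Me2CuLi (2.5 equiv, from CuI + 2 MeLi), Et2O, −78 → −45 °C; aq NH4Cl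
Reagents that add atoms: lithium dimethylcuprate, [Li+].C[Cu-]C (made in the flask from methyllithium, [Li]C, and CuI)
Why: Cuprate addition–elimination on the β-phosphoryloxy enoate (Weiler coupling) replaces the phosphate by methyl with retention, so the new C16 methyl lies cis to the ester and the trisubstituted alkene is E.

Step 6
Reactants: 12 methyl (13E)-labda-8(17),13-dien-15-oate
Product: 13 methyl (13E)-8α,17-epoxylabd-13-en-15-oate
Conditions: mCPBA (1.2 equiv), NaHCO3, CH2Cl2, 0 °C
Reagents that add atoms: mCPBA, OOC(=O)c1cccc(Cl)c1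
Why: Prilezhaev epoxidation is chemoselective for the electron-rich 1,1-disubstituted exocyclic alkene over the conjugated enoate, and attack from the α (equatorial) face anti to the axial C10 methyl gives the 8α,17-epoxide, a temporary centre erased in step 8 (any 8β-epimer converges there).

Step 7
Reactants: 13 methyl (13E)-8α,17-epoxylabd-13-en-15-oate
Product: 15 (13E)-8α,17-epoxylabd-13-en-15-ol, via epoxy enal 14 (not isolated)
Conditions: DIBAL-H (2.5 equiv), CH2Cl2, −78 °C; Rochelle salt
Reagents that add atoms: none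
Why: DIBAL-H 1,2-reduction of the α,β-unsaturated ester at −78 °C runs through the enal to the allylic alcohol faster than any epoxide opening and leaves the E geometry intact.

Step 8
Reactants: 15 (13E)-8α,17-epoxylabd-13-en-15-ol
Product: 16 (13E)-labda-7,13-diene-15,17-diol
Conditions: Et2Al–TMP (4 equiv; from TMPH, n-BuLi, Et2AlCl), toluene, 0 °C → rt; Rochelle salt
Reagents that add atoms: none
Why: Yamamoto epoxide-to-allylic-alcohol isomerisation, in which the bulky aluminium amide coordinates the epoxide oxygen and removes a syn β-hydrogen from the accessible C7 methylene in preference to the hindered C9 methine, opening the tertiary C8–O bond to give the Δ7 alkene with the C17 hydroxyl and leaving C9 untouched.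

Step 9
Reactants: 16 (13E)-labda-7,13-diene-15,17-diol
Product: 17 (13E)-labda-7,13-diene-15,17-diyl diacetate (target)
Conditions: Ac2O (3 equiv), pyridine, DMAP (5 mol%), CH2Cl2, 0 °C → rt
Reagents that add atoms: acetic anhydride, CC(=O)OC(C)=O
Why: DMAP-catalysed acylation of the two primary allylic hydroxyls gives the diacetate without touching either alkene or any stereocentre.

**Compound list**

1 | (−)-sclareol, (13R)-labd-14-ene-8α,13-diol | C=C[C@](C)(O)CC[C@H]1[C@](C)(O)CC[C@H]2C(C)(C)CCC[C@]12C | starting material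
2 | (13R)-labdane-8α,13,14,15-tetrol, C14 epimers (not isolated) | OCC(O)[C@](C)(O)CC[C@H]1[C@](C)(O)CC[C@H]2C(C)(C)CCC[C@]12C | intermediate
3 | 8α-hydroxy-14,15-dinorlabdan-13-one; 4-[(1R,2R,4aS,8aS)-2-hydroxy-2,5,5,8a-tetramethyldecahydronaphthalen-1-yl]butan-2-one | CC(=O)CC[C@H]1[C@](C)(O)CC[C@H]2C(C)(C)CCC[C@]12C | intermediate
4 | 13-oxo-14,15-dinorlabdan-8α-yl chlorosulfite (not isolated) | CC(=O)CC[C@H]1[C@](C)(OS(=O)Cl)CC[C@H]2C(C)(C)CCC[C@]12C | intermediate
5 | 14,15-dinorlabd-8(17)-en-13-one; 4-[(1S,4aS,8aS)-5,5,8a-trimethyl-2-methylidenedecahydronaphthalen-1-yl]butan-2-one | CC(=O)CC[C@H]1C(=C)CC[C@H]2C(C)(C)CCC[C@]12C | intermediate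
6 | dimethyl carbonate | COC(=O)OC | starting material
7 | potassium enolate of 5 on the methyl side (not isolated) | [K+].C=C([O-])CC[C@H]1C(=C)CC[C@H]2C(C)(C)CCC[C@]12C | intermediate
8 | potassium enolate of 9, drawn as the chelated Z form (not isolated) | [K+].COC(=O)/C=C(\[O-])CC[C@H]1C(=C)CC[C@H]2C(C)(C)CCC[C@]12C | intermediate
9 | methyl 13-oxo-16-norlabd-8(17)-en-15-oate (former acetyl CH3 is now C14, new ester carbon is C15) | COC(=O)CC(=O)CC[C@H]1C(=C)CC[C@H]2C(C)(C)CCC[C@]12C | intermediate
10 | sodium (Z)-enolate of 9 (not isolated) | [Na+].COC(=O)/C=C(\[O-])CC[C@H]1C(=C)CC[C@H]2C(C)(C)CCC[C@]12C | intermediate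
11 | methyl (13Z)-13-(diethoxyphosphoryloxy)-16-norlabda-8(17),13-dien-15-oate | COC(=O)/C=C(\OP(=O)(OCC)OCC)CC[C@H]1C(=C)CC[C@H]2C(C)(C)CCC[C@]12C | intermediate
12 | methyl (13E)-labda-8(17),13-dien-15-oate | COC(=O)/C=C(\C)CC[C@H]1C(=C)CC[C@H]2C(C)(C)CCC[C@]12C | intermediate
13 | methyl (8R,13E)-8α,17-epoxylabd-13-en-15-oate (epoxide O α, C17 β) | COC(=O)/C=C(\C)CC[C@H]1[C@]3(OC3)CC[C@H]2C(C)(C)CCC[C@]12C | intermediate
14 | (8R,13E)-8α,17-epoxylabd-13-en-15-al (not isolated) | O=C/C=C(\C)CC[C@H]1[C@]3(OC3)CC[C@H]2C(C)(C)CCC[C@]12C | intermediate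
15 | (8R,13E)-8α,17-epoxylabd-13-en-15-ol | OC/C=C(\C)CC[C@H]1[C@]3(OC3)CC[C@H]2C(C)(C)CCC[C@]12C | intermediate
16 | (13E)-labda-7,13-diene-15,17-diol (5S,9R,10S) | OC/C=C(\C)CC[C@H]1C(CO)=CC[C@H]2C(C)(C)CCC[C@]12C | intermediate
17 | (13E)-labda-7,13-diene-15,17-diyl diacetate (5S,9R,10S) | CC(=O)OC/C=C(\C)CC[C@H]1C(COC(C)=O)=CC[C@H]2C(C)(C)CCC[C@]12C | target

**Summary**

Total step count: 9. Longest linear sequence: 9 steps (1 → 17).

Steps most likely to fail:

Step 2 (dehydration beside a free methyl ketone). The ketone can trap the activated C8 centre as the cyclic enol ether (sclareol oxide), and some endocyclic alkene is expected. The fallback sets out from 3 and comes back at 5. The ketone is masked first by NaBH4 reduction to 14,15-dinorlabdane-8α,13-diol F1. The secondary hydroxyl alone is acetylated (Ac2O, pyridine) to 8α-hydroxy-14,15-dinorlabdan-13-yl acetate F2. The same SOCl2/pyridine dehydration at −78 °C then gives 14,15-dinorlabd-8(17)-en-13-yl acetate F3. Methanolysis (K2CO3, MeOH) gives 14,15-dinorlabd-8(17)-en-13-ol F4, and Dess–Martin oxidation returns 5. Minor endocyclic isomers are removed on AgNO3–SiO2 at the F3 or 5 stage.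

Step 5 (cuprate displacement of the enol phosphate). Incomplete conversion or loss of geometry would compromise the E alkene. The fallback sets out from 9 and comes back at 12. The β-keto ester is converted under Z-selective conditions (aq. LiOH, Tf2O, toluene, 5 °C) into methyl (13Z)-13-(trifluoromethylsulfonyloxy)-16-norlabda-8(17),13-dien-15-oate F5. A stereoretentive Negishi cross-coupling (MeZnCl, cat. Pd(PPh3)4, THF, rt) then installs the methyl group by a catalytic oxidative-addition/transmetallation pathway.

Step 8 (epoxide to allylic alcohol). Competing C9–H abstraction (Δ8 isomer) or Lewis-acid rearrangement of the epoxide to the C17 aldehyde are the likely problems. The fallback sets out from 12 and comes back at 16, bypassing the epoxide. Allylic oxidation of the exocyclic alkene (cat. SeO2, t-BuOOH, CH2Cl2) gives methyl (13E)-7α-hydroxylabda-8(17),13-dien-15-oate F6. PBr3 (Et2O, 0 °C) then gives, with allylic transposition (SN2'), the primary bromide methyl (13E)-17-bromolabda-7,13-dien-15-oate F7. Displacement with KOAc in DMF gives methyl (13E)-17-acetoxylabda-7,13-dien-15-oate F8. Excess DIBAL-H (CH2Cl2, −78 → 0 °C) reduces both ester groups to diol 16.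

**Further compounds**

F1 | step 2 | 14,15-dinorlabdane-8α,13-diol (C13 epimers) | CC(O)CC[C@H]1[C@](C)(O)CC[C@H]2C(C)(C)CCC[C@]12C
F2 | step 2 | 8α-hydroxy-14,15-dinorlabdan-13-yl acetate (C13 epimers) | CC(OC(C)=O)CC[C@H]1[C@](C)(O)CC[C@H]2C(C)(C)CCC[C@]12C
F3 | step 2 | 14,15-dinorlabd-8(17)-en-13-yl acetate (C13 epimers) | CC(OC(C)=O)CC[C@H]1C(=C)CC[C@H]2C(C)(C)CCC[C@]12C
F4 | step 2 | 14,15-dinorlabd-8(17)-en-13-ol (C13 epimers) | CC(O)CC[C@H]1C(=C)CC[C@H]2C(C)(C)CCC[C@]12C
F5 | step 5 | methyl (13Z)-13-(trifluoromethylsulfonyloxy)-16-norlabda-8(17),13-dien-15-oate | COC(=O)/C=C(\OS(=O)(=O)C(F)(F)F)CC[C@H]1C(=C)CC[C@H]2C(C)(C)CCC[C@]12C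
F6 | step 8 | methyl (13E)-7α-hydroxylabda-8(17),13-dien-15-oate | COC(=O)/C=C(\C)CC[C@H]1C(=C)[C@H](O)C[C@H]2C(C)(C)CCC[C@]12C
F7 | step 8 | methyl (13E)-17-bromolabda-7,13-dien-15-oate | COC(=O)/C=C(\C)CC[C@H]1C(CBr)=CC[C@H]2C(C)(C)CCC[C@]12C
F8 | step 8 | methyl (13E)-17-acetoxylabda-7,13-dien-15-oate | COC(=O)/C=C(\C)CC[C@H]1C(COC(C)=O)=CC[C@H]2C(C)(C)CCC[C@]12C
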